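## Structural features

The target is a bicyclic 3,4-dihydrochromene-2,7-dione. Ring A (C4a, C5, C6, C7, C8, C8a) is a dearomatised acylphloroglucinol in which every carbon is substituted, and it is fused through the C4a=C8a enol double bond to a six-membered enol lactone, ring B (O1, C2, C3, C4). C8 is quaternary, bears two prenyl groups and lies between the C7 ketone and the oxygen-bearing C8a. C6 bears the (2R)-2-methylbutanoyl group, whose carbonyl is chelated by the C5 enol hydroxyl. The two stereocentres, C4 (S, benzylic) and the acyl α-carbon (R), are five bonds apart, so neither can steer the other. The acyl centre is α to a carbonyl and epimerisable, whereas C4 is α to none. Fragile groups are the two trisubstituted prenyl olefins (acid), the lactone (a vinylogous anhydride and acyl donor) and the enolised triketone (air, strong base). The difficulty is twofold: building quaternary C8 between two carbonyl-type carbons, and telling apart three nearly equivalent ring oxygens (O5, O7, O8a), only one of which may become the lactone oxygen. The key step uses the fact that, without the acyl group, C5–C6–C7 is a malonyl unit and C4a and C8 are the two α-carbons of the C8a carbonyl, so malonyl dichloride can close ring A on a diprenylmethyl ketone.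

## Logic of the disconnections

**19 ⇒ 18.** Cut: O1–C2, the enol ester bond of the lactone. This vinylogous anhydride is the most labile bond of 19 and is therefore made last. The cut opens ring B and leaves a seco acid whose ring A is complete. The forward step must acylate O8a, not O5, without acid. In 18 this is prepared: O5–H is held in the hydrogen bond to the C6 acyl carbonyl, so O8a–H is the only free enol hydroxyl.

**18 ⇒ 17.** No skeletal bond is cut; the C2 carboxyl goes back to its methyl ester. The methyl ester is the inert spectator that carries this arm through carbonate, zerovalent palladium and acid chloride. The demand is a saponification that leaves the acyl α-centre and the triketone intact; the triketone is protected as its enolate.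

**17 ⇒ 14 + 15.** Cut: C6–C(acyl). The epimerisable centre stays out of all enolising steps up to ring formation and enters as a commercial acid. Placing this cut before the lactone cut is deliberate: once on C6, the acyl group distinguishes O5 from O8a. The forward step must put the acyl group on carbon, at C6 and not C4a, with its configuration kept.

**14 ⇒ 11 + 12 (key disconnection).** Cut: C4a–C5 and C7–C8. C5–C6–C7 is the carbon chain of 12, and C4a and C8 are the α-carbons of the C8a carbonyl. Ring A and the quaternary carbon vanish together, leaving an open-chain enol silane with one stereocentre. The forward step needs two C-acylations, the first at the hindered carbon. For that reason 11 is defined as the regioisomer with the C8=C8a double bond: the quaternary centre is then made in the bimolecular step and the ring closes at unhindered C4a. Acylating C4a first would leave a 1,3-dicarbonyl that enolises away from C8 and closes through oxygen to an aromatic 4-hydroxy-2-pyranone.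

**11 ⇒ 10.** Only the O–Si bond is cut. The gain is a stable ketone that can be purified. The demand is enolisation toward the more substituted α-carbon C8 in the presence of an ester, which calls for equilibrating soft enolisation and excludes amide bases.

**10 ⇒ 8.** A carboxyl group is put back on C8 (C8–CO2 bond). C8 becomes the carbon of a β-keto ester, the one position in the chain that can be alkylated twice under mild base with full regiocontrol. The ester is allyl so that it leaves under neutral conditions with zerovalent palladium; an acid-labile tert-butyl ester would endanger the prenyl groups.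

**8 ⇒ 5 + 6 (twice).** Cut: both C8–CH2 bonds to the prenyl groups. The quaternary carbon becomes an active methylene and ten carbons become a commercial bromide. The forward step needs C- over O-alkylation twice and no reaction at C4a or next to the methyl ester; a carbonate base secures the latter.

**5 ⇒ 2 + 3.** Cut: C8–C8a. The acid arm of 2 is lengthened by two carbons taken from 3 (C8 and the carboxyl that is lost later). The gain is a hemiester whose arms differ only as acid and ester. The forward step must activate the acid without letting the two arms exchange roles, which would erase the stereocentre.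

**2 ⇒ 1.** Cut: the C2–OMe bond, closing the anhydride. The stereocentre disappears because 1 has a mirror plane through C4. The absolute configuration at C4 therefore rests on one catalyst-controlled choice between two enantiotopic carbonyl groups.

## Other disconnections considered

**Alternative 1:** The cut is O1–C8a on an aromatic precursor. A 3,3-diarylpropanoic acid A1 would be oxidised with PhI(OCOCF3)2 and BF3·OEt2 so that the carboxyl oxygen bonds to an ortho carbon of the dimethoxyarene, giving (4S)-5,7-dimethoxy-4-phenylchroman-2-one A2 with C4 untouched.

- **Correction of structure.** A 3,5-dimethoxyphenyl ring cannot lead to A2. Both of its ortho carbons lie next to a methoxy-bearing carbon, so closure there gives the 6,8-dimethoxy isomer A3. The 5,7-pattern requires A1 to be (3S)-3-(2,4-dimethoxyphenyl)-3-phenylpropanoic acid, with the C–O bond formed at C6 of that ring.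
- **In favour.** The intermediates are robust arenes. C4 could come from a well-developed asymmetric conjugate arylation, as reliable as the desymmetrisation used here. The way to the bicyclic core is shorter than the way to 14; on step count to the core this alternative is the better one.
- **Against.** In the corrected A1 the carbon to be oxidised is meta to both methoxy groups, the least activated site for arene radical-cation chemistry; attack ortho or para to oxygen, or at the ipso carbon, is more likely. After A2 the route still needs demethylation, C6 acylation and dearomatising double prenylation at C8 on a phloroglucinol whose C6 and C8 are nearly alike. O- versus C-prenylation, mono- versus bis-prenylation and C6 versus C8 would each need control, under base that opens the aryl lactone. A benzylic centre on so electron-rich a ring can also racemise by reversible ring opening.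
- **Comparison.** In the chosen plan the two prenyl groups are on C8 before ring A exists, so this regiochemical problem does not arise, and both bond formations are polarity-matched acylations. Both plans keep the acyl centre to the end; on that point they are equal.

**Alternative 2:** The cut is C6–C7 and C4a–C5. The cyclobutenone A4 would be heated with ethoxyethyne A5. Ring opening to a vinylketene, [2+2] addition of the alkyne, a second four-electron opening and a six-electron closure would give the dienone A6.

- **In favour.** The conditions are neutral and thermal, with no HCl and no Lewis acid. The C–C bonds form in pericyclic steps, so there is no O-acylation competitor; on this mechanistic point the alternative is better than the chosen plan. The polarity of the ynol ether fixes the oxygen pattern, and O7 emerges as the only ketone.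
- **Against.** A4 is itself the hard part: a 4,4-diprenyl-3-ethoxycyclobutenone with the stereodefined side chain on C2 needs its own multistep synthesis, which moves the quaternary-carbon problem into a ketene cycloaddition. The six-electron closure must bond to a fully substituted diene terminus, which leaves time for ketene dimerisation and hydrogen shifts from the prenyl CH2 groups. At the temperatures needed, a 6,6-diprenylcyclohexadienone can lose a prenyl group by Cope-type migration. A6 also carries two ethyl enol ethers, at O5 and O8a, which must be told apart and cleaved with acid in the presence of prenyl groups.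
- **Comparison.** Both plans close one ring in the key step; on that they are equal. The alternative is expected to be longer overall. The O5/O8a question, answered in the chosen route by the acyl chelate, returns here in a harder form.

**Alternative 3:** The cut is C4a–C8a and C6–C7. The diketo ester A7 would be converted into its bis(trimethylsilyl) dienol ether A8 and acylated twice by 2,2-diprenylmalonyl dichloride A9 under TiCl4 or Me3SiOTf, giving the seco ester A10.

- **In favour.** This is the most convergent plan. The quaternary carbon comes from a simple malonate dialkylation, not from acylation at a hindered carbon; that is better than the chosen plan. A10 is identical with 17, so the end game is the same and the longest linear sequence is probably shorter; on step economy the alternative is the better.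
- **Against.** A7 already contains the epimerisable acyl centre, and forming A8 requires enolisation at a terminal α-carbon of the diketone. The sec-butyl methine is one of the two terminal positions, so both regiochemistry and configuration are at risk. The electrophile A9 is hindered and cannot react through a ketene, and the second acylation at the central carbon competes with closure through oxygen. TiCl4 and Me3SiOTf can trigger cation–olefin reactions of the four prenyl-type olefins.
- **Comparison.** Both are double C-acylations of silyl enol ethers with the same C/O hazard; mechanistically they are equal in kind. The polarity is reversed: in the chosen plan the hindered carbon is the nucleophile, the electrophile is small and unhindered, and the chiral acyl group is absent during ring formation.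

Key step: step 6

Assumption: of the two commercial pseudoenantiomeric catalysts, (DHQD)2AQN is taken to be the one that opens 1 to the (S)-hemiester 2; if (DHQ)2AQN does so instead, the two are exchanged and nothing else changes.

## Steps

Step 1
Reactants: 1 3-phenylglutaric anhydride (4-phenyloxane-2,6-dione)
Product: 2 (3S)-5-methoxy-5-oxo-3-phenylpentanoic acid
Conditions: MeOH (10 equiv), (DHQD)2AQN (0.3 equiv), Et2O, −40 °C
Reagents that add atoms: methanol (CO)
Why: Cinchona-alkaloid-catalysed desymmetrising alcoholysis of a prochiral cyclic anhydride: the quinuclidine nitrogen of hydroquinidine anthraquinone-1,4-diyl diether activates methanol as a general base inside a chiral pocket, so one of the two enantiotopic carbonyls is attacked and C4 of the target is set; the enantiomeric purity can be raised by crystallising the hemiester.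

Step 2
Reactants: 2 (3S)-5-methoxy-5-oxo-3-phenylpentanoic acid; 3 Meldrum's acid (2,2-dimethyl-1,3-dioxane-4,6-dione)
Product: 5 β-keto allyl ester 7-methyl 1-(prop-2-enyl) (5S)-3-oxo-5-phenylheptanedioate, via acyl Meldrum's acid 4 (not isolated)
Conditions: DCC (1.1 equiv), DMAP (1.5 equiv), CH2Cl2, 0 °C → rt; filter, aq. KHSO4 wash; then allyl alcohol (5 equiv), toluene, 90 °C
Reagents that add atoms: allyl alcohol (C=CCO)
Why: Carbodiimide-mediated C-acylation of Meldrum's acid, then thermal cycloreversion to an acylketene that allyl alcohol traps (the Meldrum's acid route to β-keto esters); the stereocentre is β to the activated carboxyl and the methyl ester is not touched under these neutral conditions.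

Step 3
Reactants: 5 7-methyl 1-(prop-2-enyl) (5S)-3-oxo-5-phenylheptanedioate; 6 prenyl bromide (1-bromo-3-methylbut-2-ene)
Product: 8 diprenyl β-keto ester 7-methyl 1-(prop-2-enyl) (5S)-2,2-bis(3-methylbut-2-enyl)-3-oxo-5-phenylheptanedioate, via monoprenyl keto ester 7 (not isolated)
Conditions: 6 (2.4 equiv), Cs2CO3 (3 equiv), MeCN, 0 → 40 °C
Reagents that add atoms: none
Why: Twofold acetoacetic-ester C-alkylation with a soft allylic SN2 electrophile builds the fully substituted carbon at the stage where it is easiest; carbonate deprotonates only the doubly activated C8 and leaves C4a and the ester α-carbon alone.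

Step 4
Reactants: 8 7-methyl 1-(prop-2-enyl) (5S)-2,2-bis(3-methylbut-2-enyl)-3-oxo-5-phenylheptanedioate
Product: 10 methyl (3S)-9-methyl-6-(3-methylbut-2-enyl)-5-oxo-3-phenyldec-8-enoate, via β-keto acid 9 (not isolated)
Conditions: Pd(OAc)2 (3 mol %), PPh3 (12 mol %), HCO2H (2.5 equiv), Et3N (3 equiv), THF, rt
Reagents that add atoms: none
Why: Tsuji-type deallylative decarboxylation: zerovalent palladium formed in situ ionises the allyl ester, formate reduces the π-allyl complex faster than it can allylate C8, and the α,α-disubstituted β-keto acid loses CO2 at room temperature; the neutral medium spares the prenyl olefins and the methyl ester.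

Step 5
Reactants: 10 methyl (3S)-9-methyl-6-(3-methylbut-2-enyl)-5-oxo-3-phenyldec-8-enoate
Product: 11 methyl (3S)-9-methyl-6-(3-methylbut-2-enyl)-3-phenyl-5-(trimethylsilyloxy)deca-5,8-dienoate
Conditions: Me3SiCl (1.5 equiv), NaI (1.5 equiv), Et3N (2 equiv), MeCN, rt, until the isomer composition no longer changes
Reagents that add atoms: chlorotrimethylsilane (C[Si](C)(C)Cl)
Why: Thermodynamic silyl enol ether formation by soft enolisation (Me3SiI made in situ, amine base) should favour the more highly substituted C8=C8a enol silane; no free enolate is formed, so the ester cannot undergo Claisen condensation, and the buffered medium keeps acid from the prenyl groups.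

Step 6
Reactants: 11 methyl (3S)-9-methyl-6-(3-methylbut-2-enyl)-3-phenyl-5-(trimethylsilyloxy)deca-5,8-dienoate; 12 malonyl dichloride (propanedioyl dichloride)
Product: 14 methyl (3S)-3-[2-hydroxy-3,3-bis(3-methylbut-2-enyl)-4,6-dioxocyclohex-1-enyl]-3-phenylpropanoate, via C8-acylated acid chloride 13 (not isolated)
Conditions: 12 (1.2 equiv), Et2O, −20 °C → rt; phosphate buffer (pH 7) work-up
Reagents that add atoms: none
Why: The C8 terminus of the tetrasubstituted enol silane attacks one acyl chloride of 12 (or the chlorocarbonylketene in equilibrium with it) in a Mukaiyama-type C-acylation; Me3SiCl leaves and 13 already holds quaternary C8. The C8a ketone of 13 can enolise only toward C4a, and that enol carbon attacks the second acyl chloride, forming C4a–C5; loss of HCl and tautomerisation give the enolised trione 14, whose vinylogous-acid stabilisation drives the sequence. The closest known reaction is the Effenberger cyclisation of ketone enol ethers with malonyl dichloride to cyclohexane-1,3,5-triones, which tolerates a fully substituted α-carbon. Ring A closes in a 6-(enolendo)-exo-trig mode, with the enol double bond inside and the acyl C=O outside the new ring. No stereocentre is created: C8 bears two identical prenyl groups and C4a ends trigonal, while C4 is β to both carbonyls, cannot enolise and keeps its configuration. The step needs carbon over oxygen acylation twice and attack at C8 before C4a: silicon on oxygen and the position of the enol double bond send the first acylation to C8, and because C8 is then quaternary the only enol left points at C4a. If oxygen closes the ring instead, the product is a non-aromatic 6-alkylidene enol lactone and not a 4-hydroxy-2-pyranone, and methoxide can reopen it to a ketone enolate placed for Dieckmann closure to 14.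

Step 7
Reactants: 14 methyl (3S)-3-[2-hydroxy-3,3-bis(3-methylbut-2-enyl)-4,6-dioxocyclohex-1-enyl]-3-phenylpropanoate; 15 (2R)-2-methylbutanoic acid
Product: 17 methyl (3S)-3-{2,6-dihydroxy-5-[(2R)-2-methylbutanoyl]-3,3-bis(3-methylbut-2-enyl)-4-oxocyclohexa-1,5-dien-1-yl}-3-phenylpropanoate, via O5 enol ester 16 (not isolated)
Conditions: 15 (1.1 equiv), DCC (1.2 equiv), DMAP (1.2 equiv), CH2Cl2, 0 °C → rt, argon
Reagents that add atoms: none
Why: Steglich O-acylation of the trione enol followed by DMAP-mediated O-to-C acyl migration through an acylpyridinium–enolate ion pair, the standard route to 2-acylcyclohexane-1,3-diones; the acyl group settles on C6 because only there is the product an enolisable, hydrogen-bonded β-triketone, whereas acylation at C4a would give a non-enolisable quaternary ketone; activating the free acid with a carbodiimide avoids the acid chloride–amine ketene pathway that would racemise the α-centre.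

Step 8
Reactants: 17 methyl (3S)-3-{2,6-dihydroxy-5-[(2R)-2-methylbutanoyl]-3,3-bis(3-methylbut-2-enyl)-4-oxocyclohexa-1,5-dien-1-yl}-3-phenylpropanoate
Product: 18 (3S)-3-{2,6-dihydroxy-5-[(2R)-2-methylbutanoyl]-3,3-bis(3-methylbut-2-enyl)-4-oxocyclohexa-1,5-dien-1-yl}-3-phenylpropanoic acid
Conditions: LiOH (4 equiv), THF–H2O (3:1), 0 °C → rt, argon; then 1 M HCl to pH 3 at 0 °C
Reagents that add atoms: lithium hydroxide ([Li+].[OH-])
Why: Saponification of the methyl ester by acyl–oxygen cleavage; under base the acyl trione is present as its delocalised enolate, which resists retro-Claisen attack and cannot be deprotonated a second time at the side-chain α-carbon, and C4 is not α to a carbonyl.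

Step 9
Reactants: 18 (3S)-3-{2,6-dihydroxy-5-[(2R)-2-methylbutanoyl]-3,3-bis(3-methylbut-2-enyl)-4-oxocyclohexa-1,5-dien-1-yl}-3-phenylpropanoic acid
Product: 19 (4S)-5-hydroxy-6-[(2R)-2-methylbutanoyl]-8,8-bis(3-methylbut-2-enyl)-4-phenyl-3,4-dihydro-2H-chromene-2,7(8H)-dione (CNP0311143.1)
Conditions: EDC·HCl (1.3 equiv), DMAP (0.1 equiv), CH2Cl2 (0.01 M), 0 °C → rt
Reagents that add atoms: none
Why: Carbodiimide-mediated intramolecular O-acylation of an enol (enol lactonisation, 6-exo-trig) at O8a–H, the only enol hydroxyl of 18 not tied into the chelated β-triketone; no acid is used, so the prenyl groups cannot cyclise onto the enol oxygens.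

## Compound list

1 | 3-phenylglutaric anhydride (4-phenyloxane-2,6-dione) | O=C1CC(c2ccccc2)CC(=O)O1 | starting material
2 | (3S)-5-methoxy-5-oxo-3-phenylpentanoic acid | OC(=O)C[C@H](c1ccccc1)CC(=O)OC | intermediate
3 | Meldrum's acid (2,2-dimethyl-1,3-dioxane-4,6-dione) | CC1(C)OC(=O)CC(=O)O1 | starting material
4 | methyl (3S)-5-(2,2-dimethyl-4,6-dioxo-1,3-dioxan-5-yl)-5-oxo-3-phenylpentanoate | CC1(C)OC(=O)C(C(=O)C[C@H](c2ccccc2)CC(=O)OC)C(=O)O1 | intermediate
5 | 7-methyl 1-(prop-2-enyl) (5S)-3-oxo-5-phenylheptanedioate | C=CCOC(=O)CC(=O)C[C@H](c1ccccc1)CC(=O)OC | intermediate
6 | prenyl bromide (1-bromo-3-methylbut-2-ene) | CC(C)=CCBr | starting material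
7 | 7-methyl 1-(prop-2-enyl) (5S)-2-(3-methylbut-2-enyl)-3-oxo-5-phenylheptanedioate (both C2 epimers) | C=CCOC(=O)C(CC=C(C)C)C(=O)C[C@H](c1ccccc1)CC(=O)OC | intermediate
8 | 7-methyl 1-(prop-2-enyl) (5S)-2,2-bis(3-methylbut-2-enyl)-3-oxo-5-phenylheptanedioate | C=CCOC(=O)C(CC=C(C)C)(CC=C(C)C)C(=O)C[C@H](c1ccccc1)CC(=O)OC | intermediate
9 | (5S)-7-methoxy-2,2-bis(3-methylbut-2-enyl)-3,7-dioxo-5-phenylheptanoic acid | OC(=O)C(CC=C(C)C)(CC=C(C)C)C(=O)C[C@H](c1ccccc1)CC(=O)OC | intermediate
10 | methyl (3S)-9-methyl-6-(3-methylbut-2-enyl)-5-oxo-3-phenyldec-8-enoate | CC(C)=CCC(CC=C(C)C)C(=O)C[C@H](c1ccccc1)CC(=O)OC | intermediate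
11 | methyl (3S)-9-methyl-6-(3-methylbut-2-enyl)-3-phenyl-5-(trimethylsilyloxy)deca-5,8-dienoate | CC(C)=CCC(CC=C(C)C)=C(O[Si](C)(C)C)C[C@H](c1ccccc1)CC(=O)OC | intermediate
12 | malonyl dichloride (propanedioyl dichloride) | ClC(=O)CC(Cl)=O | starting material
13 | methyl (3S)-6-(3-chloro-3-oxopropanoyl)-9-methyl-6-(3-methylbut-2-enyl)-5-oxo-3-phenyldec-8-enoate | ClC(=O)CC(=O)C(CC=C(C)C)(CC=C(C)C)C(=O)C[C@H](c1ccccc1)CC(=O)OC | intermediate
14 | methyl (3S)-3-[2-hydroxy-3,3-bis(3-methylbut-2-enyl)-4,6-dioxocyclohex-1-enyl]-3-phenylpropanoate | OC1=C([C@H](c2ccccc2)CC(=O)OC)C(=O)CC(=O)C1(CC=C(C)C)CC=C(C)C | intermediate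
15 | (2R)-2-methylbutanoic acid | CC[C@@H](C)C(O)=O | starting material
16 | 5-hydroxy-6-[(1S)-3-methoxy-3-oxo-1-phenylpropyl]-4,4-bis(3-methylbut-2-enyl)-3-oxocyclohexa-1,5-dien-1-yl (2R)-2-methylbutanoate | CC[C@@H](C)C(=O)OC1=CC(=O)C(CC=C(C)C)(CC=C(C)C)C(O)=C1[C@H](c1ccccc1)CC(=O)OC | intermediate
17 | methyl (3S)-3-{2,6-dihydroxy-5-[(2R)-2-methylbutanoyl]-3,3-bis(3-methylbut-2-enyl)-4-oxocyclohexa-1,5-dien-1-yl}-3-phenylpropanoate | CC[C@@H](C)C(=O)C1=C(O)C([C@H](c2ccccc2)CC(=O)OC)=C(O)C(CC=C(C)C)(CC=C(C)C)C1=O | intermediate
18 | (3S)-3-{2,6-dihydroxy-5-[(2R)-2-methylbutanoyl]-3,3-bis(3-methylbut-2-enyl)-4-oxocyclohexa-1,5-dien-1-yl}-3-phenylpropanoic acid | CC[C@@H](C)C(=O)C1=C(O)C([C@H](c2ccccc2)CC(=O)O)=C(O)C(CC=C(C)C)(CC=C(C)C)C1=O | intermediate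
19 | (4S)-5-hydroxy-6-[(2R)-2-methylbutanoyl]-8,8-bis(3-methylbut-2-enyl)-4-phenyl-3,4-dihydro-2H-chromene-2,7(8H)-dione | CC[C@@H](C)C(=O)C1=C(O)C2=C(OC(=O)C[C@H]2c2ccccc2)C(CC=C(C)C)(CC=C(C)C)C1=O | target

## Step count and least certain steps

Total steps: 9. Longest linear sequence: 9 steps (1 → 19).

**Step 6 (key step).** The most likely failures are ring closure through oxygen in the second acylation and protodesilylation of 11 (or hydrochlorination of a prenyl olefin) by the HCl released. Both arise because the second acylation is an acid-mediated reaction of a simple ketone enol in an open-chain system, with nothing to hold the oxygen away. The fallback replaces the bis-electrophile by a mono-electrophile and closes the ring under base. It sets out from 11, which is C-acylated at C8 with methyl 3-chloro-3-oxopropanoate under ZnCl2 promotion to give methyl (3S)-6-(3-methoxy-3-oxopropanoyl)-9-methyl-6-(3-methylbut-2-enyl)-5-oxo-3-phenyldec-8-enoate F1. Treatment of F1 with LiN(SiMe3)2 (2.2 equiv, THF, −78 → 0 °C) forms the C6/C4a dianion, and the C4a enolate closes on the malonyl ester in a Dieckmann condensation. The only other six-membered closure open to F1 is a reversible aldol. The fallback returns to the route at 14.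

**Step 5.** The most likely failure is enolisation toward C4a in competition with C8, because the tri- and tetrasubstituted enol ethers of an acyclic ketone differ little in energy; the C4a isomer would end as a pyranone in step 6. The fallback fixes the double bond by the position of a leaving carboxyl group instead of by equilibration. It sets out from 8: deallylation with Pd(PPh3)4 and morpholine at 0 °C gives the carboxylate of 9 without decarboxylation, and Me3SiCl converts it into trimethylsilyl (5S)-7-methoxy-2,2-bis(3-methylbut-2-enyl)-3,7-dioxo-5-phenylheptanoate F2. On warming in toluene F2 should lose CO2 through the six-membered transition state of β-keto acid decarboxylation, with silicon in the place of hydrogen. The silyl group is delivered to the ketone oxygen and the double bond to the carbon that carried the carboxyl group. The fallback returns at 11 as a single regioisomer.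

**Step 9.** The most likely failures are slow closure with competing N-acylurea formation and intermolecular acylation, and closure at O5 instead of O8a if the chelate does not hold; the hydrogen-bonded polyketone enol is a weak nucleophile. The fallback reverses the order of the end game. It sets out from 14: saponification (LiOH, THF–H2O) gives (3S)-3-[2-hydroxy-3,3-bis(3-methylbut-2-enyl)-4,6-dioxocyclohex-1-enyl]-3-phenylpropanoic acid F3. Its more nucleophilic, non-acylated trione enol is lactonised with EDC·HCl to (4S)-5-hydroxy-8,8-bis(3-methylbut-2-enyl)-4-phenyl-3,4-dihydro-2H-chromene-2,7(8H)-dione F4. C6 acylation of F4 with 15 (DCC, DMAP) follows. Under the DMAP of this last operation the lactone can migrate between O5 and O8a, and the fully chelated triketone should be the resting point. The fallback returns at 19.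

**Step 1.** The most likely failure is insufficient discrimination between the enantiotopic carbonyls with the catalyst that gives the (S)-hemiester, since pseudoenantiomeric cinchona catalysts are seldom equally selective. The fallback makes the route independent of which hemiester is the better one by exchanging the roles of the two arms. It sets out from 1, which is opened with the other catalyst to (3R)-5-methoxy-5-oxo-3-phenylpentanoic acid F5. The methyl ester of F5 (carboxyl protected as its lithium salt) undergoes crossed Claisen condensation with the lithium enolate of allyl acetate (allyl acetate, LiN(iPr)2, THF, −78 °C) to give (3S)-5,7-dioxo-3-phenyl-7-(prop-2-enyloxy)heptanoic acid F6. Methylation of the free acid of F6 with Me3SiCHN2 returns to the route at 5.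

## Further compounds

F1 | step 6 | methyl (3S)-6-(3-methoxy-3-oxopropanoyl)-9-methyl-6-(3-methylbut-2-enyl)-5-oxo-3-phenyldec-8-enoate | COC(=O)CC(=O)C(CC=C(C)C)(CC=C(C)C)C(=O)C[C@H](c1ccccc1)CC(=O)OC
F2 | step 5 | trimethylsilyl (5S)-7-methoxy-2,2-bis(3-methylbut-2-enyl)-3,7-dioxo-5-phenylheptanoate | C[Si](C)(C)OC(=O)C(CC=C(C)C)(CC=C(C)C)C(=O)C[C@H](c1ccccc1)CC(=O)OC
F3 | step 9 | (3S)-3-[2-hydroxy-3,3-bis(3-methylbut-2-enyl)-4,6-dioxocyclohex-1-enyl]-3-phenylpropanoic acid | OC1=C([C@H](c2ccccc2)CC(=O)O)C(=O)CC(=O)C1(CC=C(C)C)CC=C(C)C
F4 | step 9 | (4S)-5-hydroxy-8,8-bis(3-methylbut-2-enyl)-4-phenyl-3,4-dihydro-2H-chromene-2,7(8H)-dione | O=C1C=C(O)C2=C(OC(=O)C[C@H]2c2ccccc2)C1(CC=C(C)C)CC=C(C)C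
F5 | step 1 | (3R)-5-methoxy-5-oxo-3-phenylpentanoic acid | COC(=O)C[C@H](c1ccccc1)CC(=O)O
F6 | step 1 | (3S)-5,7-dioxo-3-phenyl-7-(prop-2-enyloxy)heptanoic acid | C=CCOC(=O)CC(=O)C[C@H](c1ccccc1)CC(=O)O
A1 | alternative 1 | (3S)-3-(2,4-dimethoxyphenyl)-3-phenylpropanoic acid | OC(=O)C[C@H](c1ccc(OC)cc1OC)c1ccccc1
A2 | alternative 1 | (4S)-5,7-dimethoxy-4-phenylchroman-2-one | COc1cc(OC)c2c(c1)OC(=O)C[C@H]2c1ccccc1
A3 | alternative 1 | (4S)-6,8-dimethoxy-4-phenylchroman-2-one | O=C1C[C@@H](c2ccccc2)c2cc(OC)cc(OC)c2O1
A4 | alternative 2 | methyl (3S)-3-[2-ethoxy-3,3-bis(3-methylbut-2-enyl)-4-oxocyclobut-1-enyl]-3-phenylpropanoate | CCOC1=C([C@H](c2ccccc2)CC(=O)OC)C(=O)C1(CC=C(C)C)CC=C(C)C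
A5 | alternative 2 | ethoxyethyne | CCOC#C
A6 | alternative 2 | methyl (3S)-3-[2,6-diethoxy-3,3-bis(3-methylbut-2-enyl)-4-oxocyclohexa-1,5-dienyl]-3-phenylpropanoate | CCOC1=C([C@H](c2ccccc2)CC(=O)OC)C(OCC)=CC(=O)C1(CC=C(C)C)CC=C(C)C
A7 | alternative 3 | methyl (3S,8R)-8-methyl-5,7-dioxo-3-phenyldecanoate | CC[C@@H](C)C(=O)CC(=O)C[C@H](c1ccccc1)CC(=O)OC
A8 | alternative 3 | methyl (3R,8R)-8-methyl-3-phenyl-5,7-bis(trimethylsilyloxy)deca-4,6-dienoate (enol ether geometries not defined) | CC[C@@H](C)C(O[Si](C)(C)C)=CC(O[Si](C)(C)C)=C[C@H](c1ccccc1)CC(=O)OC
A9 | alternative 3 | 2,2-bis(3-methylbut-2-enyl)propanedioyl dichloride | CC(C)=CCC(CC=C(C)C)(C(Cl)=O)C(Cl)=O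
A10 | alternative 3 | methyl (3S)-3-{2,6-dihydroxy-5-[(2R)-2-methylbutanoyl]-3,3-bis(3-methylbut-2-enyl)-4-oxocyclohexa-1,5-dien-1-yl}-3-phenylpropanoate | CC[C@@H](C)C(=O)C1=C(O)C([C@H](c2ccccc2)CC(=O)OC)=C(O)C(CC=C(C)C)(CC=C(C)C)C1=O
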